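Ring C of the flavone is cut at three bonds, C4a–C4, C4–C3 and O1–C2, so that C4 with its carbonyl oxygen comes from carbon monoxide, placed between ring A and an arylacetylene that carries C2, C3 and ring B. A single palladium-catalysed carbonylative annulation in diethylamine should forge all three bonds and close ring C. The feature exploited is that C4a of ring A lies between two oxygens, O1 and the 5-OH. A 2-iodoresorcinol with a mirror plane through its iodine-bearing carbon offers two identical hydroxyls, so only one flavone can arise. The future 7-oxygen, para to iodine, is a benzyl ether and the 4'-oxygen a silyl ether.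

Key step: step 8

Remark on the chemistry: aryl hydrogen sulfates are strong acids that hydrolyse on standing, so the sulfate is carried as its potassium salt and the free acid is liberated only in the last step, cold, and freeze-dried at once. The target has no stereocentre.

Step 1
Reactants: 1 phloroglucinol, 2 benzyl bromide
Product: 3 5-(benzyloxy)benzene-1,3-diol
Conditions: 1 (3 equiv), BnBr (1 equiv, slow addition), K2CO3 (1.1 equiv), DMF, 0 °C to rt
Reagents that add atoms: benzyl bromide, BrCc1ccccc1
Why: Williamson etherification of a phenoxide, in which the threefold excess of the symmetric triol should make mono-O-benzylation the main event and the unreacted triol should wash out with water.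

Step 2
Reactants: 3 5-(benzyloxy)benzene-1,3-diol, 4 chloromethyl methyl ether
Product: 5 1-(benzyloxy)-3,5-bis(methoxymethoxy)benzene
Conditions: MOMCl (2.5 equiv), i-Pr2NEt (3 equiv), CH2Cl2, 0 °C to rt
Reagents that add atoms: chloromethyl methyl ether, COCCl
Why: Amine-mediated O-alkylation of both remaining phenols (MOM acetal protection) should install two strong ortho-directing groups on either side of one ring C–H.

Step 3
Reactants: 5 1-(benzyloxy)-3,5-bis(methoxymethoxy)benzene, 6 iodine
Product: 8 5-(benzyloxy)-2-iodo-1,3-bis(methoxymethoxy)benzene, via aryllithium 7 (not isolated)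
Conditions: n-BuLi (1.1 equiv), THF, 0 °C, 1 h; then I2 (1.2 equiv), THF, −78 °C to rt; Na2S2O3 work-up
Reagents that add atoms: iodine, II
Why: Directed ortho-metalation should take place at the C–H flanked by the two chelating MOM acetals and not beside the benzyl ether, and the aryllithium is then trapped by iodine, so the halogen is placed without any regiochemical ambiguity.

Step 4
Reactants: 8 5-(benzyloxy)-2-iodo-1,3-bis(methoxymethoxy)benzene
Product: 9 5-(benzyloxy)-2-iodobenzene-1,3-diol
Conditions: HCl (1.25 M in MeOH), MeOH/THF, rt, dark; NaHCO3 quench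
Reagents that add atoms: none
Why: Acid-catalysed acetal exchange with methanol should free both phenols as dimethoxymethane leaves, and the mild, dark conditions are chosen so that the benzyl ether and the C–I bond persist.

Step 5
Reactants: 10 4-iodophenol, 11 chlorotriisopropylsilane
Product: 12 (4-iodophenoxy)triisopropylsilane
Conditions: TIPSCl (1.1 equiv), imidazole (2.2 equiv), DMF, rt
Reagents that add atoms: chlorotriisopropylsilane, CC(C)[Si](Cl)(C(C)C)C(C)C
Why: Imidazole-promoted O-silylation of a phenol should give the bulky silyl ether, chosen to survive the amine of the key step.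

Step 6
Reactants: 12 (4-iodophenoxy)triisopropylsilane, 13 trimethylsilylacetylene
Product: 14 triisopropyl{4-[(trimethylsilyl)ethynyl]phenoxy}silane
Conditions: TMS-acetylene (1.3 equiv), PdCl2(PPh3)2 (2 mol %), CuI (4 mol %), Et3N/THF, rt
Reagents that add atoms: trimethylsilylacetylene, C#C[Si](C)(C)C
Why: Sonogashira coupling of an aryl iodide with a terminal alkyne runs at room temperature and tolerates the aryl silyl ether.

Step 7
Reactants: 14 triisopropyl{4-[(trimethylsilyl)ethynyl]phenoxy}silane
Product: 15 1-ethynyl-4-[(triisopropylsilyl)oxy]benzene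
Conditions: K2CO3 (0.2 equiv), MeOH/THF, 0 °C to rt
Reagents that add atoms: none
Why: Base-catalysed methanolysis of the alkynyl C–Si bond (protodesilylation) should be much faster than attack on the hindered aryl triisopropylsilyl ether.

Step 8
Reactants: 9 5-(benzyloxy)-2-iodobenzene-1,3-diol, 15 1-ethynyl-4-[(triisopropylsilyl)oxy]benzene, 16 carbon monoxide
Product: 19 7-(benzyloxy)-5-hydroxy-2-{4-[(triisopropylsilyl)oxy]phenyl}-4H-chromen-4-one, via ynone 17 (not isolated), via enaminone 18 (not isolated)
Conditions: PdCl2(dppf) (5 mol %), CO (20 bar), 15 (1.3 equiv), Et2NH, 100–120 °C, autoclave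
Reagents that add atoms: carbon monoxide, [C-]#[O+]
Why: Zerovalent palladium, formed from PdCl2(dppf) under CO and amine, adds to the C–I bond of 9, CO inserts to give an aroylpalladium iodide, and amine-assisted alkynyl transfer from 15 with reductive elimination gives ynone 17, which creates C4a–C4 and C4–C3. Diethylamine then adds to 17 in conjugate fashion to give enaminone 18, and one of the two flanking hydroxyls displaces the amine by addition–elimination, which creates O1–C2; the whole is the known carbonylative annulation of ortho-iodophenols with terminal arylacetylenes in secondary amines. Ring C closes in a 6-endo mode, as a 6-endo-trig attack on the enaminone carbon that becomes C2, followed by loss of diethylamine. No stereocentre is formed. The step needs CO insertion to outrun direct alkynylation and aminocarbonylation, which CO pressure, the copper-free catalyst and an excess of the alkyne favour, and it needs six-membered (flavone) over five-membered (aurone) closure, which the enaminone secures because C2 is its only electrophilic carbon. Regiochemistry cannot go astray because the mirror plane of 9 makes both hydroxyls next to iodine the same, so the one not used ends as the hydrogen-bonded 5-OH and the benzyloxy group para to iodine ends at C7.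

Step 9
Reactants: 19 7-(benzyloxy)-5-hydroxy-2-{4-[(triisopropylsilyl)oxy]phenyl}-4H-chromen-4-one
Product: 20 5,7-dihydroxy-2-{4-[(triisopropylsilyl)oxy]phenyl}-4H-chromen-4-one
Conditions: H2 (1 atm), Pd/C (10 wt % Pd on carbon, cat.), EtOAc/THF, rt
Reagents that add atoms: none
Why: Catalytic hydrogenolysis of the benzyl aryl ether should free only the 7-OH, since the silyl ether is inert and the C2–C3 bond of the chromone, a vinylogous ester conjugated to two arenes, is not expected to be reduced at 1 atm.

Step 10
Reactants: 20 5,7-dihydroxy-2-{4-[(triisopropylsilyl)oxy]phenyl}-4H-chromen-4-one, 21 sulfur trioxide–pyridine complex, 22 potassium fluoride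
Product: 24 potassium 5-hydroxy-2-(4-hydroxyphenyl)-4-oxo-4H-chromen-7-yl sulfate, via pyridinium sulfate 23 (not isolated)
Conditions: SO3·pyridine (3 equiv), pyridine, rt; MeOH quench; then KF (3 equiv), MeOH, rt; C18 chromatography
Reagents that add atoms: sulfur trioxide–pyridine complex, O=S(=O)([O-])[n+]1ccccc1; potassium fluoride, [K+].[F-]
Why: O-sulfation with the SO3–amine complex should occur at the free, acidic 7-OH because the 5-OH is tied up in a hydrogen bond to the C4 carbonyl, and fluoride-induced cleavage of the aryl silyl ether (fluorodesilylation) then frees the 4'-OH without touching the sulfate monoester anion.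

Step 11
Reactants: 24 potassium 5-hydroxy-2-(4-hydroxyphenyl)-4-oxo-4H-chromen-7-yl sulfate
Product: 25 apigenin 7-sulfate (5-hydroxy-2-(4-hydroxyphenyl)-4-oxo-4H-chromen-7-yl hydrogen sulfate)
Conditions: Dowex 50W-X8 (H+ form), H2O/MeOH, 0–5 °C; freeze-dry at once
Reagents that add atoms: none
Why: Cation exchange on a strong-acid resin should replace K+ by H+ without any other change, and the cold, brief handling limits acid-catalysed hydrolysis of the aryl sulfate.

Compound list
1 | phloroglucinol (benzene-1,3,5-triol) | Oc1cc(O)cc(O)c1 | starting material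
2 | benzyl bromide | BrCc1ccccc1 | starting material
3 | 5-(benzyloxy)benzene-1,3-diol | Oc1cc(O)cc(OCc2ccccc2)c1 | intermediate
4 | chloromethyl methyl ether (MOMCl) | COCCl | starting material
5 | 1-(benzyloxy)-3,5-bis(methoxymethoxy)benzene | COCOc1cc(OCOC)cc(OCc2ccccc2)c1 | intermediate
6 | iodine | II | starting material
7 | [4-(benzyloxy)-2,6-bis(methoxymethoxy)phenyl]lithium (aryllithium, not isolated) | [Li]c1c(OCOC)cc(OCc2ccccc2)cc1OCOC | intermediate
8 | 5-(benzyloxy)-2-iodo-1,3-bis(methoxymethoxy)benzene | COCOc1cc(OCc2ccccc2)cc(OCOC)c1I | intermediate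
9 | 5-(benzyloxy)-2-iodobenzene-1,3-diol | Oc1cc(OCc2ccccc2)cc(O)c1I | intermediate
10 | 4-iodophenol | Oc1ccc(I)cc1 | starting material
11 | chlorotriisopropylsilane (TIPSCl) | CC(C)[Si](Cl)(C(C)C)C(C)C | starting material
12 | (4-iodophenoxy)triisopropylsilane | CC(C)[Si](Oc1ccc(I)cc1)(C(C)C)C(C)C | intermediate
13 | trimethylsilylacetylene | C#C[Si](C)(C)C | starting material
14 | triisopropyl{4-[(trimethylsilyl)ethynyl]phenoxy}silane | CC(C)[Si](Oc1ccc(C#C[Si](C)(C)C)cc1)(C(C)C)C(C)C | intermediate
15 | 1-ethynyl-4-[(triisopropylsilyl)oxy]benzene | C#Cc1ccc(O[Si](C(C)C)(C(C)C)C(C)C)cc1 | intermediate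
16 | carbon monoxide | [C-]#[O+] | starting material
17 | 1-[4-(benzyloxy)-2,6-dihydroxyphenyl]-3-{4-[(triisopropylsilyl)oxy]phenyl}prop-2-yn-1-one (ynone, not isolated) | O=C(C#Cc1ccc(O[Si](C(C)C)(C(C)C)C(C)C)cc1)c1c(O)cc(OCc2ccccc2)cc1O | intermediate
18 | (E)-1-[4-(benzyloxy)-2,6-dihydroxyphenyl]-3-(diethylamino)-3-{4-[(triisopropylsilyl)oxy]phenyl}prop-2-en-1-one (enaminone, not isolated) | O=C(/C=C(/N(CC)CC)c1ccc(O[Si](C(C)C)(C(C)C)C(C)C)cc1)c1c(O)cc(OCc2ccccc2)cc1O | intermediate
19 | 7-(benzyloxy)-5-hydroxy-2-{4-[(triisopropylsilyl)oxy]phenyl}-4H-chromen-4-one (7-O-benzyl-4'-O-triisopropylsilylapigenin) | O=c1cc(-c2ccc(O[Si](C(C)C)(C(C)C)C(C)C)cc2)oc2cc(OCc3ccccc3)cc(O)c12 | intermediate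
20 | 5,7-dihydroxy-2-{4-[(triisopropylsilyl)oxy]phenyl}-4H-chromen-4-one (4'-O-triisopropylsilylapigenin) | O=c1cc(-c2ccc(O[Si](C(C)C)(C(C)C)C(C)C)cc2)oc2cc(O)cc(O)c12 | intermediate
21 | sulfur trioxide–pyridine complex | O=S(=O)([O-])[n+]1ccccc1 | starting material
22 | potassium fluoride | [K+].[F-] | starting material
23 | pyridinium 5-hydroxy-4-oxo-2-{4-[(triisopropylsilyl)oxy]phenyl}-4H-chromen-7-yl sulfate (not isolated) | O=c1cc(-c2ccc(O[Si](C(C)C)(C(C)C)C(C)C)cc2)oc2cc(OS(=O)(=O)[O-])cc(O)c12.c1cc[nH+]cc1 | intermediate
24 | potassium 5-hydroxy-2-(4-hydroxyphenyl)-4-oxo-4H-chromen-7-yl sulfate | O=c1cc(-c2ccc(O)cc2)oc2cc(OS(=O)(=O)[O-])cc(O)c12.[K+] | intermediate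
25 | apigenin 7-sulfate | O=c1cc(-c2ccc(O)cc2)oc2cc(OS(=O)(=O)O)cc(O)c12 | target

Total step count: 11. Longest linear sequence: 8 steps (steps 1–4 and 8–11); the alkyne branch (steps 5–7) joins at step 8.

Steps most likely to fail

Step 8. The carbonylation may be overtaken by direct alkynylation of the aryl iodide and closure to a benzofuran, by aminocarbonylation to the diethylamide, or by reductive loss of iodine from the very electron-rich ring. The fallback uses neither palladium nor CO; it sets out from 5 and 15 and comes back at 19.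
- Lithiation of 5 as in step 3 (aryllithium 7) and a DMF quench should give 4-(benzyloxy)-2,6-bis(methoxymethoxy)benzaldehyde F1.
- Deprotonation of 15 with n-BuLi in THF at −78 °C gives {4-[(triisopropylsilyl)oxy]phenyl}ethynyllithium F2, which should add to F1 to give racemic 1-[4-(benzyloxy)-2,6-bis(methoxymethoxy)phenyl]-3-{4-[(triisopropylsilyl)oxy]phenyl}prop-2-yn-1-ol F3.
- MnO2 in CH2Cl2 should oxidise this to 1-[4-(benzyloxy)-2,6-bis(methoxymethoxy)phenyl]-3-{4-[(triisopropylsilyl)oxy]phenyl}prop-2-yn-1-one F4.
- Brief treatment with HCl in MeOH frees the two phenols to give ynone 17, which diethylamine in ethanol should convert through enaminone 18 into 19.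

Step 4. Under acid the iodine may migrate or be lost by protonation of the highly activated ipso carbon, and the released formaldehyde equivalent may alkylate the ring. The fallback avoids acid and the acetal groups altogether; it sets out from 3 and comes back at 9. Compound 3 is iodinated with I2 (1 equiv) and NaHCO3 in THF/H2O at 0 °C, the conditions under which resorcinols are iodinated kinetically at the carbon between the two hydroxyls. Any isomer iodinated next to the benzyloxy group would be removed by chromatography. This replaces steps 2–4 and makes no compound outside the list (entry F0).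

Step 10. Sulfation may stop short or lose selectivity, and premature loss of the silyl group under the pyridinium conditions would expose the 4'-oxygen to sulfation; the polar salt may also be lost on purification. The fallback carries the sulfate as a neutral, chromatographable diester; it sets out from 20 and comes back at 24.
- 2,2,2-Trichloroethyl chlorosulfate with Et3N and DMAP in THF at 0 °C should give 5-hydroxy-4-oxo-2-{4-[(triisopropylsilyl)oxy]phenyl}-4H-chromen-7-yl 2,2,2-trichloroethyl sulfate F5.
- Zn dust and HCO2NH4 in MeOH should remove the trichloroethyl group reductively to give ammonium 5-hydroxy-4-oxo-2-{4-[(triisopropylsilyl)oxy]phenyl}-4H-chromen-7-yl sulfate F6.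
- KF in MeOH then removes the silyl ether and, with loss of ammonia, leaves 24.

Further compounds
F1 | step 8 | 4-(benzyloxy)-2,6-bis(methoxymethoxy)benzaldehyde | O=Cc1c(OCOC)cc(OCc2ccccc2)cc1OCOC
F2 | step 8 | {4-[(triisopropylsilyl)oxy]phenyl}ethynyllithium | [Li]C#Cc1ccc(O[Si](C(C)C)(C(C)C)C(C)C)cc1
F3 | step 8 | racemic 1-[4-(benzyloxy)-2,6-bis(methoxymethoxy)phenyl]-3-{4-[(triisopropylsilyl)oxy]phenyl}prop-2-yn-1-ol | OC(C#Cc1ccc(O[Si](C(C)C)(C(C)C)C(C)C)cc1)c1c(OCOC)cc(OCc2ccccc2)cc1OCOC
F4 | step 8 | 1-[4-(benzyloxy)-2,6-bis(methoxymethoxy)phenyl]-3-{4-[(triisopropylsilyl)oxy]phenyl}prop-2-yn-1-one | O=C(C#Cc1ccc(O[Si](C(C)C)(C(C)C)C(C)C)cc1)c1c(OCOC)cc(OCc2ccccc2)cc1OCOC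
F0 | step 4 | none | none
F5 | step 10 | 5-hydroxy-4-oxo-2-{4-[(triisopropylsilyl)oxy]phenyl}-4H-chromen-7-yl 2,2,2-trichloroethyl sulfate | O=c1cc(-c2ccc(O[Si](C(C)C)(C(C)C)C(C)C)cc2)oc2cc(OS(=O)(=O)OCC(Cl)(Cl)Cl)cc(O)c12
F6 | step 10 | ammonium 5-hydroxy-4-oxo-2-{4-[(triisopropylsilyl)oxy]phenyl}-4H-chromen-7-yl sulfate | O=c1cc(-c2ccc(O[Si](C(C)C)(C(C)C)C(C)C)cc2)oc2cc(OS(=O)(=O)[O-])cc(O)c12.[NH4+]
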